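The retrosynthesis cuts two bonds of 2-(4-hydroxyphenyl)ethyl triacontanoate: the C13–C14 bond of the acyl chain (carbonyl carbon = C1) and the ester bond between C1 and the oxygen of the CH2CH2O arm; the phenol carries a tert-butyl carbonate meanwhile.
The feature that allows the central cut: C13–C14 is an unpolarised CH2–CH2 bond in a saturated, unbranched chain, twelve methylenes from the ester carbonyl and far from the benzene ring. Each of its carbons can therefore be generated as a primary radical from a carboxyl group, C14–C30 from stearic acid and C1–C13 from a half-ester of tetradecanedioic acid.
Forward, the chain is joined in this order: the phenol of tyrosol is masked as an electron-poor carbonate, the primary alcohol is esterified once with the C14 diacid, the free carboxyl end is coupled with stearic acid by crossed Kolbe electrolysis, and the phenol is released last.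
No ring is formed; the benzene ring is bought with tyrosol. The target has no stereocentre and no double-bond geometry, so no stereochemistry has to be set.
Key step: step 3

Assumption: the acyl chain is read from the SMILES as unbranched triacontanoyl (thirty carbons, the carbonyl carbon counted as C1).

Step 1
Reactants: 1 tyrosol (2-(4-hydroxyphenyl)ethanol); 2 di-tert-butyl dicarbonate
Product: 3 tert-butyl 4-(2-hydroxyethyl)phenyl carbonate
Conditions: NaOH (1.0 equiv), THF/H2O, 0 °C; 2 (1.05 equiv), 0 °C to rt
Reagents that add atoms: none
Why: Chemoselective O-tert-butoxycarbonylation of a phenoxide (Schotten–Baumann-type acylation): one equivalent of NaOH deprotonates only the phenol (pKa about 10) and not the primary alcohol (pKa about 16), and the aryloxide attacks 2 at 0 °C, whereas a neutral alcohol would need an acyl-transfer catalyst, which is left out.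

Step 2
Reactants: 3 tert-butyl 4-(2-hydroxyethyl)phenyl carbonate; 4 tetradecanedioic acid
Product: 5 14-{2-[4-(tert-butoxycarbonyloxy)phenyl]ethoxy}-14-oxotetradecanoic acid
Conditions: 4 (4 equiv), PPh3 (1.3 equiv), DIAD (1.3 equiv), THF, 0 °C to rt; excess 4 filtered off from cold CH2Cl2, then silica gel chromatography
Reagents that add atoms: none
Why: Mitsunobu esterification of a primary alcohol, run with a fourfold excess of the symmetrical diacid so that the activated alcohol should mostly meet a diacid still free at both ends; the medium is neutral and holds no nucleophilic acyl-transfer catalyst, so the aryl carbonate should neither migrate nor cleave, and the cheap excess diacid is recovered.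

Step 3
Reactants: 5 14-{2-[4-(tert-butoxycarbonyloxy)phenyl]ethoxy}-14-oxotetradecanoic acid; 6 stearic acid (octadecanoic acid)
Product: 7 2-[4-(tert-butoxycarbonyloxy)phenyl]ethyl triacontanoate
Conditions: 6 (4 equiv), KOH (ca. 0.08 equiv per CO2H), MeOH/hexane 3:1, undivided cell, smooth Pt foil electrodes, constant current ca. 0.25 A cm-2, 40–45 °C, polarity reversed every few minutes, stopped while the electrolyte is still acidic
Reagents that add atoms: none
Why: On smooth Pt at high current density the carboxylates of 5 and 6 form a dense adsorbed layer and each is oxidised by one electron; the acyloxy radicals lose CO2 to give a heptadecyl radical and a 12-(arylethoxycarbonyl)dodecyl radical side by side at the electrode, and their cross-combination forms the C13–C14 sp3–sp3 bond of the triacontanoyl chain. The closest known reaction type is the classical crossed (mixed) Kolbe electrolysis of a fatty acid with an alkyl hydrogen alkanedioate, the long-established chain-extension route to long-chain fatty esters; only the alkyl group of the ester differs here. No ring is closed and no stereocentre is created, so no mode of closure and no controlling element are involved. The step needs carboxylate oxidation ahead of every other anodic process: the carboxylate layer shields the surface, the benzene ring is deactivated by its carbonate substituent and is separated from the reacting carboxylate by the whole C14 chain, and both radicals are unstabilised primary radicals without an alpha heteroatom or branching, so further oxidation to cations is disfavoured. It also needs cross-coupling of 5 rather than its homocoupling, which the fourfold excess of cheap 6 favours statistically; the non-polar hydrocarbon dimer of 6 and the more polar diester dimer of 5 differ enough from 7 in polarity to be removed by chromatography. Because only a small part of the acid is neutralised and the run is stopped before the acid is used up, the electrolyte stays weakly acidic, which should keep methanolysis of the alkyl ester and of the aryl carbonate slow.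

Step 4
Reactants: 7 2-[4-(tert-butoxycarbonyloxy)phenyl]ethyl triacontanoate
Product: 8 basalethanolide B (2-(4-hydroxyphenyl)ethyl triacontanoate)
Conditions: TFA/CH2Cl2 1:4, Et3SiH (3 equiv), 0 °C to rt
Reagents that add atoms: none
Why: Acidolysis of an aryl tert-butyl carbonate: protonation, loss of the tert-butyl cation and decarboxylation release the phenol, Et3SiH reduces the cation to isobutane so that it cannot alkylate the liberated electron-rich ring, and the primary alkyl ester is inert to anhydrous TFA at room temperature.

Compound list
1 | tyrosol (2-(4-hydroxyphenyl)ethanol) | OCCc1ccc(O)cc1 | starting material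
2 | di-tert-butyl dicarbonate | CC(C)(C)OC(=O)OC(=O)OC(C)(C)C | starting material
3 | tert-butyl 4-(2-hydroxyethyl)phenyl carbonate | CC(C)(C)OC(=O)Oc1ccc(CCO)cc1 | intermediate
4 | tetradecanedioic acid | OC(=O)CCCCCCCCCCCCC(=O)O | starting material
5 | 14-{2-[4-(tert-butoxycarbonyloxy)phenyl]ethoxy}-14-oxotetradecanoic acid | OC(=O)CCCCCCCCCCCCC(=O)OCCc1ccc(OC(=O)OC(C)(C)C)cc1 | intermediate
6 | stearic acid (octadecanoic acid) | CCCCCCCCCCCCCCCCCC(=O)O | starting material
7 | 2-[4-(tert-butoxycarbonyloxy)phenyl]ethyl triacontanoate | CCCCCCCCCCCCCCCCCCCCCCCCCCCCCC(=O)OCCc1ccc(OC(=O)OC(C)(C)C)cc1 | intermediate
8 | basalethanolide B (2-(4-hydroxyphenyl)ethyl triacontanoate) | CCCCCCCCCCCCCCCCCCCCCCCCCCCCCC(=O)OCCc1ccc(O)cc1 | target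

Total step count: 4
Longest linear sequence: 4 steps (1 to 3 to 5 to 7 to 8)

Steps most likely to fail

Step 3 (crossed Kolbe electrolysis). What may go wrong: coating of the anode by the paraffin from homocoupling of the excess acid, disproportionation or overoxidation of the primary radicals instead of cross-combination, anodic attack on the benzene ring, or methanolysis of the aryl carbonate and the arylethyl ester by base formed near the cathode. The fallback sets out from 4 and 6 and moves the formation of the tyrosyl ester behind the carbon–carbon bond formation. Diacid 4 is half-esterified with a limited amount of MeOH (H2SO4 cat., toluene, reflux; monoester separated from diacid and diester by crystallisation) to methyl hydrogen tetradecanedioate F1. Crossed Kolbe electrolysis of F1 with 6 (KOH, MeOH, Pt electrodes), the classical case with a plain methyl ester and neither arene nor carbonate present, should give methyl triacontanoate F2. Saponification (KOH, EtOH/H2O, reflux, then HCl) should give triacontanoic acid F3. Mitsunobu esterification of F3 with alcohol 3 (PPh3, DIAD, THF, 40 °C) comes back to the route at 7, which is deprotected as in step 4.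

Step 2 (mono-esterification of the diacid). What may go wrong: esterification at both carboxyl groups, consumption of the Mitsunobu reagents by anhydride formation, and incomplete separation of the half-ester from the large excess of diacid. The fallback sets out from 4 and 3 and puts the statistical event on the cheapest materials, before the valuable alcohol is involved. Diacid 4 with benzyl alcohol (1 equiv), TsOH·H2O (cat.), toluene, Dean–Stark should give benzyl hydrogen tetradecanedioate F4, purified by crystallisation and chromatography. Mitsunobu coupling of F4 with 3 in equimolar amounts (PPh3, DIAD, THF, 0 °C to rt) should give benzyl 2-[4-(tert-butoxycarbonyloxy)phenyl]ethyl tetradecanedioate F5. Hydrogenolysis (H2, 10% Pd/C, EtOAc, rt) should cleave only the benzyl ester, since the 2-arylethyl ester has no benzylic C–O bond and the aryl tert-butyl carbonate is inert to hydrogen; this comes back to the route at 5.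

Step 1 (selective carbonate formation at the phenol). What may go wrong: acylation of the primary alcohol as well, or hydrolysis of the reagent and of the aryl carbonate in the aqueous base, leading to incomplete conversion. The fallback sets out from 1 and protects the alcohol first instead of relying on chemoselectivity. TBSCl (1.05 equiv), imidazole, CH2Cl2, 0 °C should silylate the more nucleophilic primary alcohol to give 4-[2-(tert-butyldimethylsilyloxy)ethyl]phenol F6. Reaction with 2 and DMAP (cat.) in CH2Cl2 should give tert-butyl 4-[2-(tert-butyldimethylsilyloxy)ethyl]phenyl carbonate F7. Mild acidic desilylation (AcOH/THF/H2O 3:1:1, rt), which the aryl carbonate tolerates, comes back to the route at 3.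

Further compounds
F1 | step 3 | methyl hydrogen tetradecanedioate (14-methoxy-14-oxotetradecanoic acid) | COC(=O)CCCCCCCCCCCCC(=O)O
F2 | step 3 | methyl triacontanoate | CCCCCCCCCCCCCCCCCCCCCCCCCCCCCC(=O)OC
F3 | step 3 | triacontanoic acid | CCCCCCCCCCCCCCCCCCCCCCCCCCCCCC(=O)O
F4 | step 2 | benzyl hydrogen tetradecanedioate (14-(benzyloxy)-14-oxotetradecanoic acid) | OC(=O)CCCCCCCCCCCCC(=O)OCc1ccccc1
F5 | step 2 | benzyl 2-[4-(tert-butoxycarbonyloxy)phenyl]ethyl tetradecanedioate | O=C(OCc1ccccc1)CCCCCCCCCCCCC(=O)OCCc1ccc(OC(=O)OC(C)(C)C)cc1
F6 | step 1 | 4-[2-(tert-butyldimethylsilyloxy)ethyl]phenol | CC(C)(C)[Si](C)(C)OCCc1ccc(O)cc1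
F7 | step 1 | tert-butyl 4-[2-(tert-butyldimethylsilyloxy)ethyl]phenyl carbonate | CC(C)(C)OC(=O)Oc1ccc(CCO[Si](C)(C)C(C)(C)C)cc1
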